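The constants to be had come from two runs that differ in their charge of partner, and the one followed here is how the highest target answers that charge.

| flask | substrate | partner | remark | time |
|---|---|---|---|---|
| south-west | 0.10 M | 0.20 M | the very flask that is asked about, followed so far |  |
| south | 0.10 M | 0.40 M | run made earlier |  |
| flask | 0.10 M | 0.200 M |  | 40 min |

| run | time / min | target / % | substrate / % |
|---|---|---|---|
| south-west | 0.833 | 9 | 14 |
| south-west | 1.50 | 15 | 3 |
| south-west | 4.00 | 22 | 4 |
| south-west | 8.00 | 13 | 1 |
| south-west | 15.0 | 7 | 2 |
| south | 0.833 | 18 | 19 |
| south | 1.50 | 29 | 5 |
| south | 4.00 | 33 | 0 |
| south | 8.00 | 17 | 1 |
| south | 15.0 | 8 | 3 |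

(readings scatter by 1.5 percentage points)

- the moment within 40 min at which there is most target
- the amount of target, in percent of the substrate charged, at that time
- the first time at which target reaches 7.1%, in the same percent, in min

- the earlier runs were read with a standard deviation of 1.5 percentage points

Two views part over the height of the top in the flask asked about, which carries 2.00 equivalents of partner, as the south-west run did. The first view says target goes with the first power of the partner. At 1.50 min the south run, with twice the partner, read 1.93 times the target of the south-west run. Dividing the south top reading of 33% by that ratio gives a top of 17.1% here. That view must then call the south-west reading of 22% too high by 4.9 points, against a scatter of 1.5 points.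

The second view is the forecast's: “The peak rises only 1.5-fold (22→33), which suggests the intermediate also leaks away partner-independently”. It puts the top at 3.7 min with 22%, and 7.1% at 0.75 min.

My own reckoning sides with the second view. I compare the two top readings through the peak order (an apparent reaction order), the power of the partner charge to which the highest target answers: 0.585. As a reading it carries their scatter, and it stands below the first power.

The flask reaches 7.1% at 0.622 min and tops at 3.06 min with 23.7%.

    target ⇌ isomer of the product (K = 30.4, k = 0.00366 /s)
    partner + intermediate → target (k = 0.0274 /M/s)
    2 partner → homo product (k = 0.00763 /M/s)
    intermediate → side product (k = 0.00425 /s)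
    substrate → intermediate (k = 0.0363 /s)

That height stands with the forecast and against the first view, whose ratio belongs to the early readings: the south run over the south-west run was 2.00 at 0.833 min, but 1.50 at 4.00 min. Carried from this flask's top, the peak order gives 17.6% at 1.20 equiv, where the neighbour flask tops at 17.0%, and 53.3% at 8.00 equivalents, where the other neighbour flask tops at 44.0%.

The earlier runs and the new flask are simulated on assumed constants.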